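Everything rests on cutting C3–C4 in the piperidine ring of lepadin H. The route exploits the 1,3-relationship of oxygen-bearing C3 and ring-fusion carbon C4a across C4. When C4 is an exocyclic methylene on the carbocycle and C3 the aldehyde of an L-alaninal unit carried by N1, the two are ene and enophile. A single aluminium-promoted carbonyl-ene reaction then makes C3–C4, closes the piperidine, creates C3 and relocates the double bond to C4a=C5, ready for one syn hydrogenation that fixes C4a and C5. The precursor is N-benzyl-N-[2-methylene-3-(5-silyloxyoctyl)cyclohexyl]-L-alaninal, built with nitrogen and side chain cis so that H5 shares the H8a face.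

Key step: step 13

Remark: atom labels (N1, C2 … C8a, side chain C1′–C8′) follow the decahydroquinoline numbering of the target in all intermediates.
Assumption: the enantiomer of the ferrocenyl diphosphine TaniaPhos that leads to the 3S conjugate adduct is used in step 4.

Step 1
Reactants: 1 (R)-2-propyloxirane; 2 allylmagnesium bromide
Product: 3 (4R)-oct-7-en-4-ol
Conditions: CuI (10 mol %), THF, −30 → 0 °C; H2O quench
Reagents that add atoms: none
Why: Copper-assisted SN2 ring opening of a terminal epoxide by an allyl Grignard reagent occurs at the unsubstituted carbon, so the carbinol centre (future C5′, R) is carried over untouched.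

Step 2
Reactants: 3 (4R)-oct-7-en-4-ol
Product: 4 tert-butyl(dimethyl)[(4R)-oct-7-en-4-yloxy]silane
Conditions: TBSCl, imidazole, DMF, rt
Reagents that add atoms: tert-butyldimethylsilyl chloride, CC(C)(C)[Si](C)(C)Cl
Why: Imidazole-promoted silylation removes the only acidic proton before the organometallic steps, and the silyl ether is cleaved only by the final acid treatment.

Step 3
Reactants: 4 tert-butyl(dimethyl)[(4R)-oct-7-en-4-yloxy]silane
Product: 6 [(4R)-8-bromooctan-4-yl]oxy(tert-butyl)dimethylsilane, via alkylzirconocene chloride 5 (not isolated)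
Conditions: Cp2Zr(H)Cl, CH2Cl2, rt; NBS, 0 °C
Reagents that add atoms: N-bromosuccinimide, O=C1CCC(=O)N1Br
Why: Hydrozirconation of the terminal alkene is anti-Markovnikov and the C–Zr bond is cleaved by electrophilic bromine, a known one-flask route from a 1-alkene to a primary bromide that leaves the silyl ether alone.

Step 4
Reactants: 6 [(4R)-8-bromooctan-4-yl]oxy(tert-butyl)dimethylsilane; 7 cyclohex-2-en-1-one
Product: 10 (2S,3S)-2-[(dimethylamino)methyl]-3-[(5R)-5-(tert-butyldimethylsilyloxy)octyl]cyclohexan-1-one, via Grignard reagent 8 (not isolated), via magnesium enolate 9 (not isolated)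
Conditions: Mg, Et2O, reflux; add to 7, CuCl (5 mol %), TaniaPhos (6 mol %), Et2O, 0 °C; [CH2=NMe2]I, CH2Cl2, −78 °C → rt
Reagents that add atoms: Eschenmoser's salt (N,N-dimethylmethyleneiminium iodide), C=[N+](C)C.[I-]
Why: Copper-catalysed asymmetric conjugate addition of a primary alkyl Grignard reagent to cyclohexenone sets C5 (S) under control of the diphosphine, and the regiodefined magnesium enolate is aminomethylated at C4a (Mannich reaction) anti to the new chain.

Step 5
Reactants: 10 (2S,3S)-2-[(dimethylamino)methyl]-3-[(5R)-5-(tert-butyldimethylsilyloxy)octyl]cyclohexan-1-one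
Product: 11 (1S,2S,3S)-2-[(dimethylamino)methyl]-3-[(5R)-5-(tert-butyldimethylsilyloxy)octyl]cyclohexan-1-ol
Conditions: Li[HB(s-Bu)3], THF, −78 °C; H2O, acid–base extraction
Reagents that add atoms: none
Why: The bulky borohydride approaches the diequatorial chair ketone along the equatorial trajectory, which should give the axial C8a alcohol (S), trans to the side chain as the later inversion requires.

Step 6
Reactants: 11 (1S,2S,3S)-2-[(dimethylamino)methyl]-3-[(5R)-5-(tert-butyldimethylsilyloxy)octyl]cyclohexan-1-ol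
Product: 13 (1S,3S)-2-methylidene-3-[(5R)-5-(tert-butyldimethylsilyloxy)octyl]cyclohexan-1-ol, via amine N-oxide 12 (not isolated)
Conditions: mCPBA (1 equiv), CH2Cl2, 0 °C; filtration through basic Al2O3; toluene, 110 °C
Reagents that add atoms: none
Why: N-Oxidation and Cope elimination (syn, H4a is the only β-hydrogen) deliver the exocyclic methylene regiospecifically and bypass the dimerisation-prone α-methylene ketone, whose hydride reduction would give the cis alcohol instead.

Step 7
Reactants: 14 benzylamine; 15 2-nitrobenzenesulfonyl chloride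
Product: 16 N-benzyl-2-nitrobenzenesulfonamide
Conditions: Et3N, CH2Cl2, 0 °C → rt
Reagents that add atoms: none
Why: Sulfonylation of the primary amine gives the acidic N–H partner needed for the Mitsunobu step and brings in the benzyl group at the same time.

Step 8
Reactants: 13 (1S,3S)-2-methylidene-3-[(5R)-5-(tert-butyldimethylsilyloxy)octyl]cyclohexan-1-ol; 16 N-benzyl-2-nitrobenzenesulfonamide
Product: 17 N-benzyl-N-{(1R,3S)-2-methylidene-3-[(5R)-5-(tert-butyldimethylsilyloxy)octyl]cyclohexyl}-2-nitrobenzenesulfonamide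
Conditions: PPh3, DIAD, toluene, 0 °C → rt
Reagents that add atoms: none
Why: Fukuyama–Mitsunobu alkylation displaces the activated axial allylic oxygen by SN2 with inversion, placing nitrogen equatorial at C8a (R) and cis to the side chain; a sulfonamide is chosen because an allylic azide would drift by [3,3] shift to the primary isomer.

Step 9
Reactants: 17 N-benzyl-N-{(1R,3S)-2-methylidene-3-[(5R)-5-(tert-butyldimethylsilyloxy)octyl]cyclohexyl}-2-nitrobenzenesulfonamide
Product: 18 (1R,3S)-N-benzyl-2-methylidene-3-[(5R)-5-(tert-butyldimethylsilyloxy)octyl]cyclohexan-1-amine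
Conditions: PhSH, K2CO3, MeCN, rt
Reagents that add atoms: none
Why: Thiolate adds to the nitroarene (Meisenheimer complex) and expels sulfur dioxide and the amine, a mild deprotection that leaves alkene, silyl ether and stereocentres untouched.

Step 10
Reactants: 19 methyl (R)-lactate
Product: 20 methyl (2R)-2-(trifluoromethylsulfonyloxy)propanoate
Conditions: Tf2O, 2,6-lutidine, CH2Cl2, −78 → 0 °C
Reagents that add atoms: trifluoromethanesulfonic anhydride, O=S(=O)(OS(=O)(=O)C(F)(F)F)C(F)(F)F
Why: O-Triflation does not touch the stereocentre (R retained) and makes the lactate electrophilic enough for a hindered amine.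

Step 11
Reactants: 18 (1R,3S)-N-benzyl-2-methylidene-3-[(5R)-5-(tert-butyldimethylsilyloxy)octyl]cyclohexan-1-amine; 20 methyl (2R)-2-(trifluoromethylsulfonyloxy)propanoate
Product: 21 methyl N-benzyl-N-{(1R,3S)-2-methylidene-3-[(5R)-5-(tert-butyldimethylsilyloxy)octyl]cyclohexyl}-L-alaninate
Conditions: 2,6-lutidine, CH2Cl2, 0 °C → rt
Reagents that add atoms: none
Why: SN2 displacement of an α-triflyloxy ester by a secondary amine proceeds with inversion, so the (R)-lactate becomes the (S)-alanine centre C2; benzyl is already on nitrogen, which avoids alkylating a doubly branched amine later.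

Step 12
Reactants: 21 methyl N-benzyl-N-{(1R,3S)-2-methylidene-3-[(5R)-5-(tert-butyldimethylsilyloxy)octyl]cyclohexyl}-L-alaninate
Product: 22 (2S)-2-[benzyl{(1R,3S)-2-methylidene-3-[(5R)-5-(tert-butyldimethylsilyloxy)octyl]cyclohexyl}amino]propanal
Conditions: i-Bu2AlH (1.1 equiv), toluene, −78 °C; MeOH, then aq. potassium sodium tartrate
Reagents that add atoms: none
Why: Partial reduction of the α-amino ester stops at the aluminium hemiacetal at low temperature and releases the aldehyde on work-up; the configurationally sensitive aldehyde is used at once without chromatography.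

Step 13
Reactants: 22 (2S)-2-[benzyl{(1R,3S)-2-methylidene-3-[(5R)-5-(tert-butyldimethylsilyloxy)octyl]cyclohexyl}amino]propanal
Product: 23 (2S,3R,8aR)-1-benzyl-2-methyl-5-[(5R)-5-(tert-butyldimethylsilyloxy)octyl]-1,2,3,4,6,7,8,8a-octahydroquinolin-3-ol
Conditions: Me2AlCl (2.2 equiv), CH2Cl2, −78 → −20 °C; aq. potassium sodium tartrate
Reagents that add atoms: none
Why: Me2AlCl (one equivalent is surrendered to the amine) activates the aldehyde, C4 of the exocyclic methylene bonds to C3 while H5 migrates to oxygen through the cyclic array O–C3–C4–C4a–C5–H, and the alcohol–aluminium complex then loses methane, so no protic acid remains to isomerise the product. The closest known reaction is the alkylaluminium-halide-promoted intramolecular carbonyl-ene cyclisation of an aldehyde onto a 1,1-disubstituted alkene whose tether sits on the central ene carbon (type 2), and Lewis-acid ene closures of N-benzyl α-amino aldehydes to 3-hydroxypiperidines are likewise known. The piperidine ring closes 6-exo-trig at the carbonyl carbon, while both alkene carbons C4 and C4a end up inside the new ring (endo with respect to the alkene). The ene process is suprafacial, so C3 must arrive on the alkene face that carries the axial H5; in the diequatorial chair of 22 this is the H8a face, which the in-plane equatorial nitrogen reaches through a boat-like six-membered array (C2 methyl pseudo-equatorial), and because oxygen must point to C5 and C2 to N1, C4 adds to the Re face of the aldehyde and C3 is formed R, trans to the methyl and cis to H8a, under control of C8a and the sacrificial C5 centre. The chair-like array on the nitrogen face, which needs an axial carbonyl and would give the 3S epimer, finds no allylic hydrogen on that face, and an open Prins-type chair with the bulky O–Al group equatorial leads to 3R as well. The step also needs regioselective hydrogen transfer, secured because H8a sits on the tether carbon out of reach of the oxygen, so that only the C4a=C5 alkene should arise.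

Step 14
Reactants: 23 (2S,3R,8aR)-1-benzyl-2-methyl-5-[(5R)-5-(tert-butyldimethylsilyloxy)octyl]-1,2,3,4,6,7,8,8a-octahydroquinolin-3-ol
Product: 24 (2S,3R,4aS,5S,8aR)-1-benzyl-2-methyl-5-[(5R)-5-(tert-butyldimethylsilyloxy)octyl]decahydroquinolin-3-ol
Conditions: H2 (1–10 bar), [Ir(cod)(PCy3)(py)]PF6 (10 mol %), CH2Cl2, rt
Reagents that add atoms: none
Why: In this hydroxyl-directed homogeneous hydrogenation, iridium held by the C3 hydroxyl delivers both hydrogens syn to the H8a face of the tetrasubstituted alkene, which is also the open face because N1, C2 and C3 fold below the alkene plane, so C4a (S) and C5 (S) are set together, cis to H8a.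

Step 15
Reactants: 24 (2S,3R,4aS,5S,8aR)-1-benzyl-2-methyl-5-[(5R)-5-(tert-butyldimethylsilyloxy)octyl]decahydroquinolin-3-ol
Product: 26 tert-butyl (2S,3R,4aS,5S,8aR)-3-hydroxy-2-methyl-5-[(5R)-5-(tert-butyldimethylsilyloxy)octyl]octahydroquinoline-1(2H)-carboxylate, via secondary amine 25 (not isolated)
Conditions: H2, Pd(OH)2/C, MeOH, rt; filter; Boc2O, Et3N, CH2Cl2, 40 °C
Reagents that add atoms: di-tert-butyl dicarbonate, CC(C)(C)OC(=O)OC(=O)OC(C)(C)C
Why: Benzyl hydrogenolysis is run only after the ring alkene is gone, so no allylic C–N bond is at risk, and carbamate formation then blocks N1 so that only the C3 hydroxyl can be acylated.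

Step 16
Reactants: 26 tert-butyl (2S,3R,4aS,5S,8aR)-3-hydroxy-2-methyl-5-[(5R)-5-(tert-butyldimethylsilyloxy)octyl]octahydroquinoline-1(2H)-carboxylate; 27 (2E,4E)-octa-2,4-dienoic acid
Product: 29 tert-butyl (2S,3R,4aS,5S,8aR)-2-methyl-3-[(2E,4E)-octa-2,4-dienoyloxy]-5-[(5R)-5-(tert-butyldimethylsilyloxy)octyl]octahydroquinoline-1(2H)-carboxylate, via mixed anhydride 28 (not isolated)
Conditions: 2,4,6-Cl3C6H2COCl, Et3N, THF, rt; 26, DMAP, toluene, rt
Reagents that add atoms: none
Why: Yamaguchi esterification acylates hindered secondary alcohols with retention at C3 and, unlike an acid chloride with base, does not pass through a ketene that could scramble the diene geometry.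

Step 17
Reactants: 29 tert-butyl (2S,3R,4aS,5S,8aR)-2-methyl-3-[(2E,4E)-octa-2,4-dienoyloxy]-5-[(5R)-5-(tert-butyldimethylsilyloxy)octyl]octahydroquinoline-1(2H)-carboxylate
Product: 30 lepadin H, (2S,3R,4aS,5S,8aR)-5-[(5R)-5-hydroxyoctyl]-2-methyldecahydroquinolin-3-yl (2E,4E)-octa-2,4-dienoate
Conditions: TFA–H2O (9:1), CH2Cl2, 0 °C → rt; aq. NaHCO3
Reagents that add atoms: none
Why: Aqueous acid removes the carbamate (loss of isobutene and carbon dioxide) and the secondary silyl ether in one operation, while the dienoate ester and all six stereocentres are inert to these conditions.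

Compound list
1 | (R)-2-propyloxirane | CCC[C@@H]1CO1 | starting material
2 | allylmagnesium bromide | C=CC[Mg]Br | starting material
3 | (4R)-oct-7-en-4-ol | C=CCC[C@H](O)CCC | intermediate
4 | tert-butyl(dimethyl)[(4R)-oct-7-en-4-yloxy]silane | C=CCC[C@H](O[Si](C)(C)C(C)(C)C)CCC | intermediate
5 | chlorobis(cyclopentadienyl)[(5R)-5-(tert-butyldimethylsilyloxy)octyl]zirconium | Cl[Zr](CCCC[C@H](O[Si](C)(C)C(C)(C)C)CCC)(C1C=CC=C1)C1C=CC=C1 | intermediate
6 | [(4R)-8-bromooctan-4-yl]oxy(tert-butyl)dimethylsilane | BrCCCC[C@H](O[Si](C)(C)C(C)(C)C)CCC | intermediate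
7 | cyclohex-2-en-1-one | O=C1C=CCCC1 | starting material
8 | [(5R)-5-(tert-butyldimethylsilyloxy)octyl]magnesium bromide | Br[Mg]CCCC[C@H](O[Si](C)(C)C(C)(C)C)CCC | intermediate
9 | bromomagnesium (3S)-3-[(5R)-5-(tert-butyldimethylsilyloxy)octyl]cyclohex-1-en-1-olate | Br[Mg]OC1=C[C@@H](CCCC[C@H](O[Si](C)(C)C(C)(C)C)CCC)CCC1 | intermediate
10 | (2S,3S)-2-[(dimethylamino)methyl]-3-[(5R)-5-(tert-butyldimethylsilyloxy)octyl]cyclohexan-1-one | O=C1CCC[C@H](CCCC[C@H](O[Si](C)(C)C(C)(C)C)CCC)[C@H]1CN(C)C | intermediate
11 | (1S,2S,3S)-2-[(dimethylamino)methyl]-3-[(5R)-5-(tert-butyldimethylsilyloxy)octyl]cyclohexan-1-ol | O[C@H]1CCC[C@H](CCCC[C@H](O[Si](C)(C)C(C)(C)C)CCC)[C@H]1CN(C)C | intermediate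
12 | N-oxide of 11 | O[C@H]1CCC[C@H](CCCC[C@H](O[Si](C)(C)C(C)(C)C)CCC)[C@H]1C[N+](C)(C)[O-] | intermediate
13 | (1S,3S)-2-methylidene-3-[(5R)-5-(tert-butyldimethylsilyloxy)octyl]cyclohexan-1-ol | O[C@H]1CCC[C@H](CCCC[C@H](O[Si](C)(C)C(C)(C)C)CCC)C1=C | intermediate
14 | benzylamine | NCc1ccccc1 | starting material
15 | 2-nitrobenzenesulfonyl chloride | O=S(=O)(Cl)c1ccccc1[N+](=O)[O-] | starting material
16 | N-benzyl-2-nitrobenzenesulfonamide | O=S(=O)(NCc1ccccc1)c1ccccc1[N+](=O)[O-] | intermediate
17 | N-benzyl-N-{(1R,3S)-2-methylidene-3-[(5R)-5-(tert-butyldimethylsilyloxy)octyl]cyclohexyl}-2-nitrobenzenesulfonamide | O=S(=O)(c1ccccc1[N+](=O)[O-])N(Cc1ccccc1)[C@@H]1CCC[C@H](CCCC[C@H](O[Si](C)(C)C(C)(C)C)CCC)C1=C | intermediate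
18 | (1R,3S)-N-benzyl-2-methylidene-3-[(5R)-5-(tert-butyldimethylsilyloxy)octyl]cyclohexan-1-amine | c1ccccc1CN[C@@H]1CCC[C@H](CCCC[C@H](O[Si](C)(C)C(C)(C)C)CCC)C1=C | intermediate
19 | methyl (R)-lactate | C[C@@H](O)C(=O)OC | starting material
20 | methyl (2R)-2-(trifluoromethylsulfonyloxy)propanoate | C[C@@H](OS(=O)(=O)C(F)(F)F)C(=O)OC | intermediate
21 | methyl N-benzyl-N-{(1R,3S)-2-methylidene-3-[(5R)-5-(tert-butyldimethylsilyloxy)octyl]cyclohexyl}-L-alaninate | COC(=O)[C@H](C)N(Cc1ccccc1)[C@@H]1CCC[C@H](CCCC[C@H](O[Si](C)(C)C(C)(C)C)CCC)C1=C | intermediate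
22 | (2S)-2-[benzyl{(1R,3S)-2-methylidene-3-[(5R)-5-(tert-butyldimethylsilyloxy)octyl]cyclohexyl}amino]propanal | O=C[C@H](C)N(Cc1ccccc1)[C@@H]1CCC[C@H](CCCC[C@H](O[Si](C)(C)C(C)(C)C)CCC)C1=C | intermediate
23 | (2S,3R,8aR)-1-benzyl-2-methyl-5-[(5R)-5-(tert-butyldimethylsilyloxy)octyl]-1,2,3,4,6,7,8,8a-octahydroquinolin-3-ol | O[C@@H]1CC2=C(CCCC[C@H](O[Si](C)(C)C(C)(C)C)CCC)CCC[C@H]2N(Cc2ccccc2)[C@H]1C | intermediate
24 | (2S,3R,4aS,5S,8aR)-1-benzyl-2-methyl-5-[(5R)-5-(tert-butyldimethylsilyloxy)octyl]decahydroquinolin-3-ol | O[C@@H]1C[C@H]2[C@@H](CCCC[C@H](O[Si](C)(C)C(C)(C)C)CCC)CCC[C@H]2N(Cc2ccccc2)[C@H]1C | intermediate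
25 | (2S,3R,4aS,5S,8aR)-2-methyl-5-[(5R)-5-(tert-butyldimethylsilyloxy)octyl]decahydroquinolin-3-ol | O[C@@H]1C[C@H]2[C@@H](CCCC[C@H](O[Si](C)(C)C(C)(C)C)CCC)CCC[C@H]2N[C@H]1C | intermediate
26 | tert-butyl (2S,3R,4aS,5S,8aR)-3-hydroxy-2-methyl-5-[(5R)-5-(tert-butyldimethylsilyloxy)octyl]octahydroquinoline-1(2H)-carboxylate | O[C@@H]1C[C@H]2[C@@H](CCCC[C@H](O[Si](C)(C)C(C)(C)C)CCC)CCC[C@H]2N(C(=O)OC(C)(C)C)[C@H]1C | intermediate
27 | (2E,4E)-octa-2,4-dienoic acid | CCC/C=C/C=C/C(=O)O | starting material
28 | (2E,4E)-octa-2,4-dienoic 2,4,6-trichlorobenzoic anhydride | CCC/C=C/C=C/C(=O)OC(=O)c1c(Cl)cc(Cl)cc1Cl | intermediate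
29 | tert-butyl (2S,3R,4aS,5S,8aR)-2-methyl-3-[(2E,4E)-octa-2,4-dienoyloxy]-5-[(5R)-5-(tert-butyldimethylsilyloxy)octyl]octahydroquinoline-1(2H)-carboxylate | CCC/C=C/C=C/C(=O)O[C@@H]1C[C@H]2[C@@H](CCCC[C@H](O[Si](C)(C)C(C)(C)C)CCC)CCC[C@H]2N(C(=O)OC(C)(C)C)[C@H]1C | intermediate
30 | lepadin H | CCC/C=C/C=C/C(=O)O[C@@H]1C[C@H]2[C@@H](CCCC[C@H](O)CCC)CCC[C@H]2N[C@H]1C | target

Total step count: 17. Longest linear sequence: 15 (steps 1–6, 8, 9, 11–17); steps 7 and 10 are one-step side branches.

Steps most likely to fail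

Step 13. The tether may fail to hold the aldehyde over the H5 face. The reaction then slips into open cationic closure or methyl transfer from aluminium, and control at C3 erodes. The fallback sets out from 22 and comes back at 23; it decouples ring formation from the control of C3. Aldehyde 22 is closed under the stronger Lewis acid MeAlCl2 (CH2Cl2, −78 °C) without regard to C3. This should give 23 together with its epimer (2S,3S,8aR)-1-benzyl-2-methyl-5-[(5R)-5-(tert-butyldimethylsilyloxy)octyl]-1,2,3,4,6,7,8,8a-octahydroquinolin-3-ol F1. The mixture is oxidised with Dess–Martin periodinane and NaHCO3 to the single amino ketone (2S,8aR)-1-benzyl-2-methyl-5-[(5R)-5-(tert-butyldimethylsilyloxy)octyl]-1,4,6,7,8,8a-hexahydroquinolin-3(2H)-one F2. NaBH4 in MeOH at low temperature attacks axially on the chair with the C2 methyl equatorial and should return the equatorial 3R alcohol 23.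

Step 14. The tertiary amine may deactivate the iridium catalyst, or the hindered tetrasubstituted double bond may migrate before it is reduced, with loss of facial control. The fallback sets out from 23 and comes back at 26; it gives up coordination control in favour of control by molecular shape. Compound 23 is hydrogenated as its acetate salt over a heterogeneous catalyst (H2 at elevated pressure, Pd(OH)2/C, EtOH–AcOH). It should adsorb through the open H8a face, and the benzyl group is cleaved in the same operation. This leads directly to amine 25, which is converted with Boc2O into 26 as in step 15.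

Step 8. The bulky sulfonamide anion may attack the exocyclic CH2 terminus with allylic transposition, or the activated alcohol may eliminate to a diene, instead of undergoing direct displacement. The fallback sets out from 11 and comes back at 17; the substitution is moved ahead of alkene formation, so that no allylic terminus exists. The saturated axial alcohol 11 is coupled with 16 under the same Mitsunobu conditions to give N-benzyl-N-{(1R,2S,3S)-2-[(dimethylamino)methyl]-3-[(5R)-5-(tert-butyldimethylsilyloxy)octyl]cyclohexyl}-2-nitrobenzenesulfonamide F3. Selective oxidation of the dimethylamino group with mCPBA gives the corresponding amine N-oxide F4. Cope elimination of F4 in hot toluene then reveals the methylene group of 17.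

Further compounds
F1 | step 13 | (2S,3S,8aR)-1-benzyl-2-methyl-5-[(5R)-5-(tert-butyldimethylsilyloxy)octyl]-1,2,3,4,6,7,8,8a-octahydroquinolin-3-ol | O[C@H]1CC2=C(CCCC[C@H](O[Si](C)(C)C(C)(C)C)CCC)CCC[C@H]2N(Cc2ccccc2)[C@H]1C
F2 | step 13 | (2S,8aR)-1-benzyl-2-methyl-5-[(5R)-5-(tert-butyldimethylsilyloxy)octyl]-1,4,6,7,8,8a-hexahydroquinolin-3(2H)-one | O=C1CC2=C(CCCC[C@H](O[Si](C)(C)C(C)(C)C)CCC)CCC[C@H]2N(Cc2ccccc2)[C@H]1C
F0 | step 14 | none | none
F3 | step 8 | N-benzyl-N-{(1R,2S,3S)-2-[(dimethylamino)methyl]-3-[(5R)-5-(tert-butyldimethylsilyloxy)octyl]cyclohexyl}-2-nitrobenzenesulfonamide | O=S(=O)(c1ccccc1[N+](=O)[O-])N(Cc1ccccc1)[C@@H]1CCC[C@H](CCCC[C@H](O[Si](C)(C)C(C)(C)C)CCC)[C@H]1CN(C)C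
F4 | step 8 | N-oxide of F3 | O=S(=O)(c1ccccc1[N+](=O)[O-])N(Cc1ccccc1)[C@@H]1CCC[C@H](CCCC[C@H](O[Si](C)(C)C(C)(C)C)CCC)[C@H]1C[N+](C)(C)[O-]
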